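**Retrosynthetic overview**
- (−)-Carinol ⇐ global O-debenzylation ⇐ its bis(benzyl ether) ⇐ ozonolysis/NaBH4 of an (E)-propenyl group used as a masked CH2OH at C3.
- Key disconnection: the C2–C3 (lignan 8–8') bond, made by a hydroxyl-tethered allylboration of an achiral α-hydroxy ketone with an α-stereogenic (S,Z)-allylboronate. This single step sets both stereocentres.
- The allylboronate ⇐ sparteine-mediated lithiation–borylation of ethyl N,N-diisopropylcarbamate with a (Z)-alkenyl–Bpin ⇐ Z-selective cross-metathesis of O-benzyleugenol with vinyl–Bpin.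
- The α-hydroxy ketone ⇐ arylacetyl chloride + tris(trimethylsilyloxy)ethylene.
- No ring is formed in the route; the target is acyclic and both arenes are purchased.

Assumption: the target is the (2S,3S) isomer encoded by the SMILES; compounds 1, 3, 7, 9, (+)-sparteine and the Mo metathesis catalyst are taken as purchasable.

**Route**

Step 1
Reactants: 1, 2-[4-(benzyloxy)-3-methoxyphenyl]acetic acid
Product: 2, 2-[4-(benzyloxy)-3-methoxyphenyl]acetyl chloride
Conditions: (COCl)2, cat. DMF, CH2Cl2, 0 °C → rt
Reagents that add atoms: oxalyl chloride, ClC(=O)C(=O)Cl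
Why: DMF-catalysed acid chloride formation; the aryl benzyl and methyl ethers are inert and no stereocentre is involved.

Step 2
Reactants: 2; 3, tris(trimethylsilyloxy)ethylene
Product: 4, 1-[4-(benzyloxy)-3-methoxyphenyl]-3-hydroxypropan-2-one
Conditions: 3 (2.2 equiv), neat, 95 °C, 3 h; then 0.6 M HCl, dioxane, 85 °C, 30 min
Reagents that add atoms: 3, C[Si](C)(C)OC=C(O[Si](C)(C)C)O[Si](C)(C)C (supplies the CH2OH carbon and oxygen)
Why: Wissner hydroxymethyl ketone synthesis (C-acylation of the ketene acetal, then hydrolysis and decarboxylation of the α-hydroxy-β-keto acid); no stereocentre.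

Step 3
Reactants: 5, eugenol (4-allyl-2-methoxyphenol)
Product: 6, 4-allyl-1-(benzyloxy)-2-methoxybenzene
Conditions: BnBr, K2CO3, acetone, reflux
Reagents that add atoms: benzyl bromide, BrCc1ccccc1
Why: Williamson etherification of the phenol; the terminal alkene is untouched.

Step 4
Reactants: 6; 7, vinylboronic acid pinacol ester
Product: 8, (Z)-2-{3-[4-(benzyloxy)-3-methoxyphenyl]prop-1-en-1-yl}-4,4,5,5-tetramethyl-1,3,2-dioxaborolane
Conditions: 7 (3 equiv), Z-selective Mo monoaryloxide–pyrrolide alkylidene catalyst (5 mol %), C6H6, 22 °C, 100 torr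
Reagents that add atoms: 7, C=CB1OC(C)(C)C(C)(C)O1
Why: Kinetically Z-selective olefin cross-metathesis of a terminal alkene with vinyl–Bpin (the large aryloxide forces both metallacyclobutane substituents syn), which sets the Z geometry needed later; ethers are tolerated.

Step 5
Reactants: 8; 9, ethyl N,N-diisopropylcarbamate
Product: 10, (S,Z)-2-{5-[4-(benzyloxy)-3-methoxyphenyl]pent-3-en-2-yl}-4,4,5,5-tetramethyl-1,3,2-dioxaborolane
Conditions: 9 (1.3 equiv), s-BuLi (1.25 equiv), (+)-sparteine, Et2O, −78 °C, 5 h; then 8, −78 °C, 1 h; MgBr2·OEt2, → reflux, 2 h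
Reagents that add atoms: 9, CCOC(=O)N(C(C)C)C(C)C (supplies the CH3–CH unit)
Why: Hoppe–Aggarwal lithiation–borylation: (+)-sparteine gives the (R)-α-lithio carbamate, which borylates with retention and then undergoes 1,2-migration of the alkenyl group with inversion, giving the (S)-B-bearing carbon with the Z-alkene intact.

Step 6
Reactants: 10; 4
Product: 11, (2S,3S,4E)-2,3-bis[4-(benzyloxy)-3-methoxybenzyl]hex-4-ene-1,2-diol
Conditions: 10 (1.25 equiv), n-BuLi (1.2 equiv), THF, −78 °C, 15 min; TFAA (1.15 equiv), −78 °C, 30 min; then 4 (1.0 equiv), −78 → −20 °C; NaOH/H2O2, 0 °C work-up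
Reagents that add atoms: none (all heavy atoms come from 10 and 4)
Why: Proposed new method: hydroxyl-tethered, chirality-transferring allylboration of a ketone. The in situ allyl(butyl)borinic ester exchanges its alkoxide for the CH2OH of 4, so the ketone is delivered intramolecularly through a bicyclo[3.2.1] chair transition state. In it the CH2O–B bridge must be axial and the ArCH2 of the ketone equatorial, which fixes the C2 face even though the two ketone substituents are sterically alike. The Z-γ-CH2Ar is axial, and A(1,3) strain forces the α-methyl equatorial, so the (S)-C–B centre dictates the allyl face, giving (2S,3S) and an E-propenyl group. The closest known reactions are the ligand-exchange-directed allyl/crotylboration of α-hydroxy ketones with achiral dialkoxyboranes and the 1,3-chirality-transfer allylboration of aldehydes by α-substituted allyl–Bpin reagents activated as borinic esters; their combination on a ketone to set a tertiary carbinol and its neighbour is not established.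

Step 7
Reactants: 11
Product: 12, (2S,3S)-2,3-bis[4-(benzyloxy)-3-methoxybenzyl]butane-1,2,4-triol
Conditions: O3, CH2Cl2/MeOH, −78 °C (Sudan III end point); then NaBH4, −78 → 0 °C
Reagents that add atoms: ozone, [O-][O+]=O (oxygen of the new CH2OH)
Why: Ozonolysis with reductive borohydride work-up converts the propenyl group to CH2OH; the dye end point spares the electron-rich arenes, and the aldehyde is trapped as a lactol by the C1-OH and reduced cold, so C3 does not epimerise.

Step 8
Reactants: 12
Product: 13, (−)-carinol, (2S,3S)-2,3-bis(4-hydroxy-3-methoxybenzyl)butane-1,2,4-triol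
Conditions: H2 (1 atm), 10% Pd/C, EtOAc/MeOH, rt
Reagents that add atoms: none
Why: Catalytic hydrogenolysis cleaves both aryl benzyl ethers; the aliphatic alcohols and both stereocentres are unaffected.

**Compound list**
1 | 2-[4-(benzyloxy)-3-methoxyphenyl]acetic acid | COc1cc(CC(=O)O)ccc1OCc1ccccc1 | starting material
2 | 2-[4-(benzyloxy)-3-methoxyphenyl]acetyl chloride | COc1cc(CC(=O)Cl)ccc1OCc1ccccc1 | intermediate
3 | tris(trimethylsilyloxy)ethylene | C[Si](C)(C)OC=C(O[Si](C)(C)C)O[Si](C)(C)C | starting material
4 | 1-[4-(benzyloxy)-3-methoxyphenyl]-3-hydroxypropan-2-one | COc1cc(CC(=O)CO)ccc1OCc1ccccc1 | intermediate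
5 | eugenol | COc1cc(CC=C)ccc1O | starting material
6 | 4-allyl-1-(benzyloxy)-2-methoxybenzene | COc1cc(CC=C)ccc1OCc1ccccc1 | intermediate
7 | vinylboronic acid pinacol ester | C=CB1OC(C)(C)C(C)(C)O1 | starting material
8 | (Z)-2-{3-[4-(benzyloxy)-3-methoxyphenyl]prop-1-en-1-yl}-4,4,5,5-tetramethyl-1,3,2-dioxaborolane | COc1cc(C/C=C\B2OC(C)(C)C(C)(C)O2)ccc1OCc1ccccc1 | intermediate
9 | ethyl N,N-diisopropylcarbamate | CCOC(=O)N(C(C)C)C(C)C | starting material
10 | (S,Z)-2-{5-[4-(benzyloxy)-3-methoxyphenyl]pent-3-en-2-yl}-4,4,5,5-tetramethyl-1,3,2-dioxaborolane | C[C@H](B1OC(C)(C)C(C)(C)O1)/C=C\Cc1ccc(OCc2ccccc2)c(OC)c1 | intermediate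
11 | (2S,3S,4E)-2,3-bis[4-(benzyloxy)-3-methoxybenzyl]hex-4-ene-1,2-diol | COc1cc(C[C@@H](/C=C/C)[C@](O)(CO)Cc2ccc(OCc3ccccc3)c(OC)c2)ccc1OCc1ccccc1 | intermediate
12 | (2S,3S)-2,3-bis[4-(benzyloxy)-3-methoxybenzyl]butane-1,2,4-triol | COc1cc(C[C@@H](CO)[C@](O)(CO)Cc2ccc(OCc3ccccc3)c(OC)c2)ccc1OCc1ccccc1 | intermediate
13 | (−)-carinol, (2S,3S)-2,3-bis(4-hydroxy-3-methoxybenzyl)butane-1,2,4-triol | COc1cc(C[C@@H](CO)[C@](O)(CO)Cc2ccc(O)c(OC)c2)ccc1O | target

**Totals**
Total steps: 8. Longest linear sequence: 6 (steps 3–8, from eugenol).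

**Three steps most likely to fail**
1. Step 6 (proposed new step). Risks are incomplete O–B exchange, which would allow untethered addition and give the C2 epimer, and protodeboronation or 1,3-boron shift of the activated reagent. Fallback (known chemistry): make the same C2–C3 bond by a chelation-controlled Ireland–Claisen rearrangement with 1,3-chirality transfer. Esterify racemic 2-(benzyloxy)-3-[4-(benzyloxy)-3-methoxyphenyl]propanoic acid with (S,Z)-5-[4-(benzyloxy)-3-methoxyphenyl]pent-3-en-2-ol (from (S)-but-3-yn-2-ol by Cu-catalysed alkyne benzylation and Lindlar reduction). Treat with LiHMDS/TMSCl, −78 °C → rt; the chelated enolate and Z-allyl chair give the (2S,3S) acid. Then LiAlH4, O3/NaBH4 and H2/Pd–C.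
2. Step 5 (lithiation–borylation with a Z-alkenyl boronate). Risks are deprotonation of the doubly activated ArCH2 and erosion of ee or Z geometry. Fallback: auxiliary-controlled Matteson homologation. Transesterify 8 to its 1,2-dicyclohexylethanediol boronate, insert LiCHCl2/ZnCl2, then displace chloride with MeMgBr to give the same α-methyl allylboronate, with the stereocentre set by the diol.
3. Step 4 (Z-selective cross-metathesis). Risks are an air-sensitive catalyst, Z/E erosion and isomerisation of the allylarene. Fallback: alkyne route. Couple 4-(benzyloxy)-3-methoxybenzyl chloride with ethynylmagnesium bromide (CuCl), then carry out Rh-catalysed trans-hydroboration of the terminal alkyne with pinacolborane to give 8.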